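**Retrosynthetic overview**
- Feature: ring A is a benzoylphloroglucinol with a single ether oxygen. Its prenyloxy-bearing carbon lies ortho to the benzoyl-bearing carbon, the same relation as the enol-ether oxygen and the ketone of O-prenylated benzoylacetone. The carbon between the two hydroxyl-bearing carbons carries the CH2 bridge.
- Ring A is formed first, by cutting two bonds: ring CH to the hydroxyl carbon para to the benzoyl group, and benzoyl-bearing carbon to the hydroxyl carbon ortho to it. The benzoyl-bearing carbon, the ether carbon and the ring CH come from the γ-dienolate of the prenyl enol ether of benzoylacetone. The two hydroxyl carbons and the bridge-bearing carbon between them, with a propanoate arm, come from a malonyl half-ester chloride.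
- Ring B is formed second, from that arm (bridge CH2, the bridge-bearing ring carbon and the enol carbon next to it). A crossed Claisen condensation with 3-methylbutan-2-one adds the acyl-bearing carbon and the isobutyryl group. A [3+3] annulation of the β-diketone dianion with dimethyl 2,2-dimethylmalonate then makes the two remaining ring bonds, one on each side of the gem-dimethyl unit.
- The two phenols of ring A are carried as triisopropylsilyl ethers between the two ring formations and are freed by fluoride, because the aryl prenyl ether would not survive acid.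

Key step: step 6

Remark: the target has no stereocentre. Ring B is drawn as one enol tautomer of the acylfilicinic acid and all its keto–enol tautomers are treated as the same compound. The CH centres of 7, 8, 9, 11 and 19 are racemic or enolised.

Step 1
Reactants: 1 benzoylacetone (1-phenylbutane-1,3-dione)
Product: 2 (E)-3-methoxy-1-phenylbut-2-en-1-one
Conditions: HC(OMe)3 (1.5 equiv), TsOH·H2O (2 mol%), MeOH, rt
Reagents that add atoms: trimethyl orthoformate, COC(OC)OC
Why: Acid-catalysed enol etherification (orthoester method); the non-conjugated acetyl carbonyl is more electrophilic than the benzoyl carbonyl, so the ether should form there and give the conjugated, thermodynamically preferred E isomer.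

Step 2
Reactants: 2 (E)-3-methoxy-1-phenylbut-2-en-1-one; 3 prenol (3-methylbut-2-en-1-ol)
Product: 4 (E)-3-(3-methylbut-2-enyloxy)-1-phenylbut-2-en-1-one
Conditions: 3 (3 equiv), PPTS (5 mol%), toluene, 60 °C, 5 Å molecular sieves (MeOH uptake)
Reagents that add atoms: none
Why: Acid-catalysed alkoxy exchange of a β-alkoxy enone (vinylogous transesterification by addition–elimination at the β-carbon) is pulled to the prenyl ether by removal of methanol, while the weak pyridinium acid and 60 °C are too mild to ionise prenol or to trigger Claisen rearrangement of the allyl vinyl ether; the double-bond geometry has no bearing on step 6.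

Step 3
Reactants: 5 benzyl methyl malonate; 6 methyl acrylate
Product: 7 1-benzyl 1,3-dimethyl propane-1,1,3-tricarboxylate (racemic)
Conditions: 5 (2 equiv), DBU (5 mol%), MeCN, 0 °C → rt, slow addition of 6
Reagents that add atoms: none
Why: Base-catalysed Michael addition of the malonate to the acrylate; the excess of 5 and slow addition of 6 hold back a second addition, and the new CH centre is racemic and later lost.

Step 4
Reactants: 7 1-benzyl 1,3-dimethyl propane-1,1,3-tricarboxylate
Product: 8 5-methoxy-2-(methoxycarbonyl)-5-oxopentanoic acid (racemic)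
Conditions: H2 (1 atm), 10% Pd/C, EtOAc, rt
Reagents that add atoms: none
Why: Hydrogenolysis of the benzyl ester frees exactly one malonate carboxyl under neutral conditions, which avoids an unselective partial saponification among three methyl esters, and room temperature keeps the malonic half acid from decarboxylating.

Step 5
Reactants: 8 5-methoxy-2-(methoxycarbonyl)-5-oxopentanoic acid
Product: 9 dimethyl 2-(chlorocarbonyl)pentanedioate (racemic)
Conditions: (COCl)2 (1.2 equiv), DMF (cat.), CH2Cl2, 0 °C → rt; concentrated and used crude
Reagents that add atoms: oxalyl chloride, O=C(Cl)C(=O)Cl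
Why: Standard conversion of a carboxylic acid into its chloride with oxalyl chloride under DMF catalysis; no base is present, so the acidic α-CH is left alone.

Step 6
Reactants: 4 (E)-3-(3-methylbut-2-enyloxy)-1-phenylbut-2-en-1-one (2.1 equiv); 9 dimethyl 2-(chlorocarbonyl)pentanedioate (1.0 equiv)
Product: 12 methyl 3-[3-benzoyl-2,6-dihydroxy-4-(3-methylbut-2-enyloxy)phenyl]propanoate, via lithium dienolate 10 (not isolated), via acyclic keto diester 11 (not isolated)
Conditions: LiN(iPr)2 (2.1 equiv), THF, −78 °C; 9, −78 °C; AcOH (1.2 equiv), −78 °C; DBU (4 equiv), −78 → 40 °C; aq. citric acid work-up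
Reagents that add atoms: none
Why: LiN(iPr)2 removes the most acidic C–H of 4, on the enol-ether methyl group, and the terminal carbon of dienolate 10, activated both as an enol-ether β-carbon and as the γ-position of the enolate, is acylated by 9 to form the bond between the future ring CH and the hydroxyl carbon para to the benzoyl group, while the second equivalent of 10 takes up the acidic malonyl-type proton of 11 and returns 4 for recovery. After neutralisation with AcOH, DBU regenerates a monoanion of 11 whose extended enolate attacks the activated β-keto ester carbonyl through the carbon α to the benzoyl group in a 6-(enolexo)-exo-trig Claisen closure (the bond between the benzoyl-bearing carbon and the hydroxyl carbon ortho to it), and loss of methanol and enolisation should give the arene with the enol-ether oxygen retained as the aryl prenyl ether. The closest known reactions are the γ-acylation of lithium dienolates of β-alkoxy enones and enoates and the base-induced Claisen cyclisation of 3,5,7-trioxo esters to acylphloroglucinols. No stereocentre is formed. The step needs C- over O-acylation and γ- over α-attack (double activation of the terminal carbon, and O-acylated material is returned by enolate transacylation), Claisen over aldol closure (the aldol adduct of the propanoate-bearing carbon onto the benzoyl carbonyl is quaternary at that carbon, cannot dehydrate to an arene and reverts) and Claisen over Dieckmann attack of the future ring CH on the side-chain ester (closing the monoanion under an amidine base keeps the β-keto ester the most electrophilic carbonyl, whereas a dianion would deactivate it). The O-prenyl group also blocks pyranone formation through the enol-ether oxygen.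

Step 7
Reactants: 12 methyl 3-[3-benzoyl-2,6-dihydroxy-4-(3-methylbut-2-enyloxy)phenyl]propanoate
Product: 13 methyl 3-[3-benzoyl-4-(3-methylbut-2-enyloxy)-2,6-bis(triisopropylsilyloxy)phenyl]propanoate
Conditions: iPr3SiOTf (2.6 equiv), 2,6-lutidine (4 equiv), CH2Cl2, 0 °C → rt
Reagents that add atoms: triisopropylsilyl trifluoromethanesulfonate, CC(C)[Si](OS(=O)(=O)C(F)(F)F)(C(C)C)C(C)C
Why: The silyl triflate is reactive enough for the hydrogen-bonded, flanked hydroxyl ortho to the benzoyl group as well as the hydroxyl para to it, and the resulting base-stable triisopropylsilyl ethers can later be removed by fluoride without acid.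

Step 8
Reactants: 13 methyl 3-[3-benzoyl-4-(3-methylbut-2-enyloxy)-2,6-bis(triisopropylsilyloxy)phenyl]propanoate; 14 3-methylbutan-2-one
Product: 16 1-[3-benzoyl-4-(3-methylbut-2-enyloxy)-2,6-bis(triisopropylsilyloxy)phenyl]-6-methylheptane-3,5-dione, via lithium enolate 15 (not isolated)
Conditions: 14 (3.2 equiv), LiN(iPr)2 (3.0 equiv), THF, −78 °C; 13, −78 → 0 °C; aq. NH4Cl
Reagents that add atoms: none
Why: Crossed Claisen condensation of the kinetic methyl-side lithium enolate 15 with the methyl ester, driven by deprotonation of the β-diketone formed; acylation at the isopropyl methine would give a non-enolisable diketone and is not productive, and the benzophenone carbonyl, flanked by two ortho oxygen substituents, is too hindered to add the enolate.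

Step 9
Reactants: 16 1-[3-benzoyl-4-(3-methylbut-2-enyloxy)-2,6-bis(triisopropylsilyloxy)phenyl]-6-methylheptane-3,5-dione; 17 dimethyl 2,2-dimethylmalonate
Product: 20 4-{[3-benzoyl-4-(3-methylbut-2-enyloxy)-2,6-bis(triisopropylsilyloxy)phenyl]methyl}-3,5-dihydroxy-6,6-dimethyl-2-(2-methylpropanoyl)cyclohexa-2,4-dien-1-one, via dilithium dianion 18 (not isolated), via trioxo ester 19 (not isolated)
Conditions: LiN(iPr)2 (3.3 equiv), THF, −78 → 0 °C; 17 (1.2 equiv), 0 °C → rt; aq. NH4Cl, then citric acid to pH 3
Reagents that add atoms: none
Why: LiN(iPr)2 deprotonates 16 at the central methylene between the two carbonyls and then at the less hindered outer α-methylene next to the arylmethyl carbon (not the isopropyl methine) to dianion 18, whose terminal carbanion is acylated by one ester of the non-enolisable diester 17 (dianion acylation of a β-diketone), and in the resulting 3,5,7-trioxo ester 19 the carbon between the isobutyryl carbonyl and the chain ketone closes onto the second ester in a 6-exo-trig Claisen condensation favoured by the gem-dimethyl group and by formation of the strongly stabilised acylfilicinic acid anion; the third equivalent of base covers the acidic proton created by the first acylation.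

Step 10
Reactants: 20 4-{[3-benzoyl-4-(3-methylbut-2-enyloxy)-2,6-bis(triisopropylsilyloxy)phenyl]methyl}-3,5-dihydroxy-6,6-dimethyl-2-(2-methylpropanoyl)cyclohexa-2,4-dien-1-one
Product: 21 sarothralin, 4-{[3-benzoyl-2,6-dihydroxy-4-(3-methylbut-2-enyloxy)phenyl]methyl}-3,5-dihydroxy-6,6-dimethyl-2-(2-methylpropanoyl)cyclohexa-2,4-dien-1-one
Conditions: Bu4NF (3 equiv), AcOH (3 equiv), THF, 0 °C → rt; aq. citric acid work-up
Reagents that add atoms: none
Why: Fluoride cleaves both aryl silyl ethers through Si–F bond formation under buffered, essentially neutral conditions that should leave the aryl prenyl ether, the benzophenone and the enolised β-triketone of ring B intact.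

**Compound list**
1 | benzoylacetone (1-phenylbutane-1,3-dione) | CC(=O)CC(=O)c1ccccc1 | starting material
2 | (E)-3-methoxy-1-phenylbut-2-en-1-one | C/C(OC)=C\C(=O)c1ccccc1 | intermediate
3 | prenol (3-methylbut-2-en-1-ol) | CC(C)=CCO | starting material
4 | (E)-3-(3-methylbut-2-enyloxy)-1-phenylbut-2-en-1-one | C/C(OCC=C(C)C)=C\C(=O)c1ccccc1 | intermediate
5 | benzyl methyl malonate | COC(=O)CC(=O)OCc1ccccc1 | starting material
6 | methyl acrylate | C=CC(=O)OC | starting material
7 | 1-benzyl 1,3-dimethyl propane-1,1,3-tricarboxylate (racemic) | COC(=O)CCC(C(=O)OC)C(=O)OCc1ccccc1 | intermediate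
8 | 5-methoxy-2-(methoxycarbonyl)-5-oxopentanoic acid (racemic) | COC(=O)CCC(C(=O)O)C(=O)OC | intermediate
9 | dimethyl 2-(chlorocarbonyl)pentanedioate (racemic) | COC(=O)CCC(C(=O)Cl)C(=O)OC | intermediate
10 | lithium (1Z)-3-(3-methylbut-2-enyloxy)-1-phenylbuta-1,3-dien-1-olate (formed in the flask, geometry presumed Z) | [Li+].[O-]/C(=C\C(=C)OCC=C(C)C)c1ccccc1 | intermediate
11 | dimethyl 2-[(E)-3-(3-methylbut-2-enyloxy)-5-oxo-5-phenylpent-3-enoyl]pentanedioate (formed in the flask, held as its lithium enolate until the AcOH quench) | COC(=O)CCC(C(=O)OC)C(=O)C/C(OCC=C(C)C)=C\C(=O)c1ccccc1 | intermediate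
12 | methyl 3-[3-benzoyl-2,6-dihydroxy-4-(3-methylbut-2-enyloxy)phenyl]propanoate | COC(=O)CCc1c(O)cc(OCC=C(C)C)c(C(=O)c2ccccc2)c1O | intermediate
13 | methyl 3-[3-benzoyl-4-(3-methylbut-2-enyloxy)-2,6-bis(triisopropylsilyloxy)phenyl]propanoate | COC(=O)CCc1c(O[Si](C(C)C)(C(C)C)C(C)C)cc(OCC=C(C)C)c(C(=O)c2ccccc2)c1O[Si](C(C)C)(C(C)C)C(C)C | intermediate
14 | 3-methylbutan-2-one | CC(=O)C(C)C | starting material
15 | lithium 3-methylbut-1-en-2-olate (formed in the flask) | [Li+].[O-]C(=C)C(C)C | intermediate
16 | 1-[3-benzoyl-4-(3-methylbut-2-enyloxy)-2,6-bis(triisopropylsilyloxy)phenyl]-6-methylheptane-3,5-dione | CC(C)C(=O)CC(=O)CCc1c(O[Si](C(C)C)(C(C)C)C(C)C)cc(OCC=C(C)C)c(C(=O)c2ccccc2)c1O[Si](C(C)C)(C(C)C)C(C)C | intermediate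
17 | dimethyl 2,2-dimethylmalonate | COC(=O)C(C)(C)C(=O)OC | starting material
18 | dilithium dianion of 16 (dienediolate, formed in the flask, geometry not defined) | [Li+].[Li+].CC(C)C([O-])=CC([O-])=CCc1c(O[Si](C(C)C)(C(C)C)C(C)C)cc(OCC=C(C)C)c(C(=O)c2ccccc2)c1O[Si](C(C)C)(C(C)C)C(C)C | intermediate
19 | methyl 4-{[3-benzoyl-4-(3-methylbut-2-enyloxy)-2,6-bis(triisopropylsilyloxy)phenyl]methyl}-2,2,8-trimethyl-3,5,7-trioxononanoate (formed in the flask as its enolate) | COC(=O)C(C)(C)C(=O)C(Cc1c(O[Si](C(C)C)(C(C)C)C(C)C)cc(OCC=C(C)C)c(C(=O)c2ccccc2)c1O[Si](C(C)C)(C(C)C)C(C)C)C(=O)CC(=O)C(C)C | intermediate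
20 | 4-{[3-benzoyl-4-(3-methylbut-2-enyloxy)-2,6-bis(triisopropylsilyloxy)phenyl]methyl}-3,5-dihydroxy-6,6-dimethyl-2-(2-methylpropanoyl)cyclohexa-2,4-dien-1-one | CC(C)=CCOc1cc(O[Si](C(C)C)(C(C)C)C(C)C)c(CC2=C(O)C(C)(C)C(=O)C(C(=O)C(C)C)=C2O)c(O[Si](C(C)C)(C(C)C)C(C)C)c1C(=O)c1ccccc1 | intermediate
21 | sarothralin | CC(C)=CCOc1cc(O)c(CC2=C(O)C(C)(C)C(=O)C(C(=O)C(C)C)=C2O)c(O)c1C(=O)c1ccccc1 | target

Total step count: 10. Longest linear sequence: 8 steps (steps 3 to 10, from benzyl methyl malonate).

**Steps most likely to fail**

Step 6. Proton transfer from the α-CH of 9 to dienolate 10 may outrun C–C bond formation. Acylation may take place at the enolate oxygen or at the carbon α to the benzoyl group instead of the terminal carbon. On warming, the dienolate may undergo an anion-accelerated [3,3] shift of the prenyl group. In the closing stage, Dieckmann attack of the methylene between the enol-ether carbon and the new ketone on the side-chain ester, or lactone trapping of the reversible aldol adduct, may drain material. The fallback sets out from 4 and separates the two bond formations. The dienolate is trapped with Me3SiCl (LiN(iPr)2, THF, −78 °C) as the silyl dienol ether trimethyl{[(1Z)-3-(3-methylbut-2-enyloxy)-1-phenylbuta-1,3-dien-1-yl]oxy}silane F1. This neutral diene is acylated at its terminal carbon by 9 in CH2Cl2 (−78 °C → rt, a vinylogous Mukaiyama-type acylation as known for 1,3-bis(silyloxy)dienes and acid chlorides, with no basic species present), and 11 is isolated. Isolated 11 is then closed with DBU in toluene, and the route is rejoined at 12.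

Step 9. Acylation of the hindered terminal carbanion by the α-quaternary ester may be slow. Proton transfer from the first acylation product may stall the dianion. Ring closure may start through oxygen. The amide base may transfer hydride to the diaryl ketone, or silyl groups may migrate to the enolate. The fallback makes the two ring-B bonds in the opposite order. From 17, half-saponification (KOH, 1 equiv, MeOH, then acidification) gives 3-methoxy-2,2-dimethyl-3-oxopropanoic acid F2, and (COCl)2 with catalytic DMF gives methyl 3-chloro-2,2-dimethyl-3-oxopropanoate F3. Setting out from 16, soft enolisation (MgCl2, pyridine, CH2Cl2, 0 °C → rt) and F3 acylate the central carbon of the β-diketone to give the triacylmethane methyl 4-{3-[3-benzoyl-4-(3-methylbut-2-enyloxy)-2,6-bis(triisopropylsilyloxy)phenyl]propanoyl}-2,2,6-trimethyl-3,5-dioxoheptanoate F4. LiN(iPr)2 (2.2 equiv, THF, −78 → 0 °C) then removes a proton from the methylene next to the arylmethyl carbon of F4, and Dieckmann attack of that carbon on the ester closes ring B, so the route is rejoined at 20.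

Step 8. Self-aldol reaction of the ketone may outpace the Claisen condensation, conversion of the unactivated ester may stay incomplete, and the methoxide released may start to remove a silyl group. The fallback sets out from 13 and changes the acyl donor. The ester is converted into the Weinreb amide 3-[3-benzoyl-4-(3-methylbut-2-enyloxy)-2,6-bis(triisopropylsilyloxy)phenyl]-N-methoxy-N-methylpropanamide F5 (MeNH(OMe)·HCl, iPrMgCl, THF, −20 °C). F5 then acylates lithium enolate 15 (THF, −78 → 0 °C) without release of alkoxide before work-up, and the route is rejoined at 16.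

Further compounds
F1 | step 6 | trimethyl{[(1Z)-3-(3-methylbut-2-enyloxy)-1-phenylbuta-1,3-dien-1-yl]oxy}silane | C=C(OCC=C(C)C)/C=C(\O[Si](C)(C)C)c1ccccc1
F2 | step 9 | 3-methoxy-2,2-dimethyl-3-oxopropanoic acid | COC(=O)C(C)(C)C(=O)O
F3 | step 9 | methyl 3-chloro-2,2-dimethyl-3-oxopropanoate | COC(=O)C(C)(C)C(=O)Cl
F4 | step 9 | methyl 4-{3-[3-benzoyl-4-(3-methylbut-2-enyloxy)-2,6-bis(triisopropylsilyloxy)phenyl]propanoyl}-2,2,6-trimethyl-3,5-dioxoheptanoate | COC(=O)C(C)(C)C(=O)C(C(=O)C(C)C)C(=O)CCc1c(O[Si](C(C)C)(C(C)C)C(C)C)cc(OCC=C(C)C)c(C(=O)c2ccccc2)c1O[Si](C(C)C)(C(C)C)C(C)C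
F5 | step 8 | 3-[3-benzoyl-4-(3-methylbut-2-enyloxy)-2,6-bis(triisopropylsilyloxy)phenyl]-N-methoxy-N-methylpropanamide | CON(C)C(=O)CCc1c(O[Si](C(C)C)(C(C)C)C(C)C)cc(OCC=C(C)C)c(C(=O)c2ccccc2)c1O[Si](C(C)C)(C(C)C)C(C)C
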